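## Analysis of the target

Target 18 is a 7,7′-epoxylignan: one tetrahydrofuran ring (O1, C2, C3, C4, C5) with identical 4-hydroxy-3,5-dimethoxyphenyl groups on C2 and C5 and hydroxymethyl arms (carbons C3′ and C4′) on C3 and C4. The four contiguous stereocentres are (2S,3R,4S,5R): the two aryl groups are cis to each other, the two arms are cis to each other, and each aryl group is trans to the arm next to it. A mirror plane through O1 and the midpoint of C3–C4 makes the compound meso, so only relative configuration has to be controlled and every chiral intermediate can be racemic. The bonds O1–C2 and O1–C5 are benzylic and para to a free phenol, so they ionise easily under acid; the arenes are electron-rich enough for oxidation and Friedel–Crafts reactions; and each primary hydroxyl sits where it could compete for a benzylic cation. The hard part is the cis relation between C3 and C4: neither carbon can be epimerised in the target, and this relation must coexist with a trans relation to each aryl group, whereas C2 and C5 are correctable benzylic centres. The strategy rests on reading O1, C5, C4, C3 and C3′ as a γ-butyrolactone with C3′ as the carbonyl carbon; a C3=C4 double bond turns it into a 5-aryl butenolide in which C4 is an electrophile and C3, after conjugate addition, a nucleophile. C4′ can then be brought in as a carbanion and C2, with its aryl group, as an aldehyde carbon.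

## Retrosynthetic reasoning

From 18 to 16. Only protecting groups come off at the end: the phenols of 18 are carried as benzyl ethers (17) and the primary hydroxyls as acetates (16). No skeletal bond is cut. What is gained is that the benzylic ether bonds cannot ionise through a quinone methide while bases and nucleophiles are in use, and that the arms cannot act as nucleophiles. Forward, a methanolysis precedes a neutral hydrogenolysis, so that base never meets a free para-hydroxybenzyl ether.

From 16 to 15. The ring is opened at O1–C2, giving the 1,4-diol 15. This bond is chosen because C2 is benzylic and its C–O bond forms reversibly under acid. The forward ring closure can then run under thermodynamic control and place the C2 aryl group trans to the C3 arm whatever the configuration of the C2 carbinol was. Cutting a ring C–C bond instead would give up this self-correction. The forward reaction has to ionise a benzylic hydroxyl without touching C3 and C4 and without letting the arms compete, which is why they are acetylated.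

From 15 to 12. Diol 15 is the bis-acetate of tetraol 14, and 14 is the reduction product of lactone 13, in which O1–C5 is the alkyl C–O bond of the lactone and C3′ its carbonyl carbon. The hydroxyl on C4′ of 13 is traced back to a C–Si bond in 12. These are changes of oxidation level only. They move the problem to the relative configuration of a trisubstituted γ-lactone, where trans,trans is the natural outcome.

From 12 to 8, 10 and 3. Two bonds are cut in one operation, C4–C4′ and C2–C3. Both flank C3–C4, so the C3/C4 relation is set in the same flask, and the three components (butenolide 8, Grignard reagent 10, aldehyde 3) all carry their carbons at the right oxidation level. The forward reaction must add the C4′ carbanion to C4 anti to the C5 aryl group and then trap the enolate at C3 with 3 anti to the new C4 substituent. The trans lactone becomes the cis arms of 18 because C3′ and C2 exchange their roles as ring member and substituent when the lactone is replaced by the tetrahydrofuran.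

From 8 to 3 and 4. Butenolide 8 is opened at its acyl C–O bond to the Z-hydroxy enoate 7, the semihydrogenation product of ynoate 6. Ynoate 6 is cut at C4–C5 into aldehyde 3 and acetylide 5, made from ethyl propiolate 4. This is chosen because it delivers the Z geometry needed for lactonisation from an alkyne and uses the same aldehyde 3 that later supplies C2.

From 3 and 10 to starting materials. Aldehyde 3 is the benzyl ether of syringaldehyde 1, made with benzyl bromide 2. Reagent 10 is the magnesium insertion product of chlorosilane 9.

## Alternatives that were turned down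

Alternative 1: Twofold decarboxylative arylation of a symmetric core.
- Disconnection: both aryl–carbon bonds (C2–aryl and C5–aryl) are cut, leaving the meso cis-2,5-dicarboxylic acid A1 (acetoxymethyl arms trans to the neighbouring carboxyl groups) and two equivalents of aryl bromide A2.
- Forward key step: under dual nickel/photoredox catalysis each carboxylate of A1 is oxidised and loses CO2, and the α-oxy radical is coupled with A2. The product A3 is the same compound as 16.
- For it: the core with its cis arms would come from a [4+2] cycloaddition and an oxidative alkene cleavage of commodity chemicals. Everything stays meso, α-alkoxy acids are good radical precursors, and no hydroxyls need to be differentiated.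
- Against it: each coupling passes through a planar α-oxy radical, so the configuration of C2 and C5 built into A1 is erased. It must be re-established twice at nickel, with only the neighbouring arm as control element. A2 carries three alkoxy donors and should add slowly to low-valent nickel, which gives protodecarboxylation time to compete. The benzylic ether C–H bonds of A3 are themselves candidates for further photo-oxidation.
- Comparison: on step count and symmetry this plan is stronger. The chosen route offers instead aryl–carbon bonds that exist from the first step, polar C–C bond formations with a known facial bias, and a thermodynamic handle on C2 and C5 in place of two kinetically set radical couplings.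

Alternative 2: Formal [3+2] of a donor–acceptor cyclopropane with aldehyde 3.
- Disconnection: O1–C5 and C2–C3 are cut. C2 is again aldehyde 3; C3, C4 and C5 come from the fused cyclopropane lactone A4, whose acceptor carbon (C3) bears the lactone carbonyl and a methyl ester and whose donor carbon (C5) bears the aryl group.
- Forward key step: the Lewis acid A5, Sn(OTf)2, chelates the two carbonyls. The aldehyde oxygen attacks the benzylic carbon with inversion as the cyclopropane opens, and the enolate closes onto the aldehyde carbon, giving the cis-fused furofuranone ester A6.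
- For it: the ring, O1–C5, C2–C3 and the 2,5-cis relation arise in one step of a well-understood type, and the lactone tether guarantees 3,4-cis. Neither thermodynamic equilibration nor selective acetylation is needed; on these points it is stronger than the chosen route.
- Against it: because the donor carbon is inverted, the 4,5-trans relation requires the aryl group of A4 on the concave face, cis to the lactone CH2. That means cyclopropanation of a Z-alkene to the more hindered isomer; the easily made convex isomer would give 4,5-cis. With so electron-rich a donor the opening may instead become fully ionic, and the outcome is then hard to predict. The extra ester on C3 must be removed, and dealkoxycarbonylation creates an enolate at C3 with O1 in the β position, which invites E1cB opening of the new ring. A4 itself needs about five steps from 3.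
- Comparison: overall length is similar. The chosen route has no carbon to excise, a precursor (8) three steps from commodity materials, and a lactone that tolerates the key-step conditions.

Alternative 3: Ketene [2+2] on a dihydrofuran.
- Disconnection: the exocyclic bonds C3–C3′ and C4–C4′ are cut together, leading back to the cis-2,5-diaryl-2,5-dihydrofuran A7. Both arm carbons come from one ketene.
- Forward key step: dichloroketene A9, generated in the flask from trichloroacetyl chloride A8 and zinc, adds across C3=C4 of A7 on the face opposite both aryl groups, giving the fused dichlorocyclobutanone A10.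
- For it: all relative configuration is fixed in one step. The arms are cis because both new bonds belong to one four-membered ring, and 2,3- and 4,5-trans follow because both aryl groups shield the same face. On stereochemical economy it is the strongest of the four plans.
- Against it: A7 is a doubly benzylic and doubly allylic cyclic ether. The ZnCl2 formed with the ketene can ionise it, the ring oxygen can be acylated by the electrophilic ketene (with sigmatropic rearrangement to follow), and loss of two hydrogens gives an aromatic furan. Making A7 cis is a stereochemical problem of its own, since cyclodehydration of an ene-diol passes through the same allylic benzylic cation. The bond between the carbonyl and CCl2 carbons of A10 is not in the target; cutting it and bringing both carbons to the alcohol level costs four to five further steps.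
- Comparison: the chosen route keeps O1–C5 in a lactone that is inert to organometallic reagents and sets C3/C4 on a robust substrate. It pays with a longer end game and one selective acetylation.

Key step: step 5

Remark on the chemistry: 18 is meso, so all chiral intermediates are made and used as racemates and each SMILES shows one enantiomer. For 12 to 15 the SMILES shows one of the two C2-carbinol epimers, which are carried on together. Atom labels O1, C2–C5, C3′ and C4′ always refer to the numbering of 18.

## Route

Step 1
Reactants: 1 syringaldehyde (4-hydroxy-3,5-dimethoxybenzaldehyde); 2 benzyl bromide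
Product: 3 4-(benzyloxy)-3,5-dimethoxybenzaldehyde
Conditions: K2CO3, DMF, 60 °C
Reagents that add atoms: none
Why: Williamson ether synthesis: the phenoxide of 1 displaces bromide from 2 (SN2) and the aldehyde is untouched. The benzyl ether masks the para-phenol that would otherwise open quinone-methide pathways later.

Step 2
Reactants: 4 ethyl propiolate; 3 4-(benzyloxy)-3,5-dimethoxybenzaldehyde
Product: 6 rac-ethyl 4-[4-(benzyloxy)-3,5-dimethoxyphenyl]-4-hydroxybut-2-ynoate, via ethyl 3-lithiopropiolate 5 (not isolated)
Conditions: LiN(iPr)2, THF, −78 °C; then 3, −78 °C; AcOH quench at −78 °C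
Reagents that add atoms: none
Why: Deprotonation of 4 gives acetylide 5, which adds 1,2 to the aldehyde of 3 (carbonyl addition of a lithium acetylide). The new carbinol centre (future C5) is racemic, which suffices for a meso target, and the cold acidic quench prevents retro-addition.

Step 3
Reactants: 6 rac-ethyl 4-[4-(benzyloxy)-3,5-dimethoxyphenyl]-4-hydroxybut-2-ynoate
Product: 8 rac-5-[4-(benzyloxy)-3,5-dimethoxyphenyl]furan-2(5H)-one, via Z-hydroxy enoate 7 (not isolated)
Conditions: H2 (1 atm), Pd/CaCO3 poisoned with Pb(OAc)2, quinoline, EtOAc, rt; filter; then PPTS (cat.), toluene, 50 °C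
Reagents that add atoms: none
Why: Semihydrogenation on lead-poisoned palladium delivers H2 syn and stops at Z-enoate 7, in which hydroxyl and ester are held cis, so mild acid closes the lactone by intramolecular transesterification with loss of ethanol. The aryl benzyl ether is not cleaved on the poisoned catalyst, and PPTS is too weak to ionise the benzylic alcohol.

Step 4
Reactants: 9 (chloromethyl)isopropoxydimethylsilane
Product: 10 [(isopropoxydimethylsilyl)methyl]magnesium chloride (THF solution, titrated, used at once)
Conditions: Mg turnings, BrCH2CH2Br (cat.), THF, rt to 40 °C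
Reagents that add atoms: magnesium, [Mg]
Why: Magnesium inserts into the C–Cl bond of the α-silyl alkyl chloride (Grignard formation). The reagent is a hydroxymethyl anion equivalent because its C–Si bond can later be oxidised.

Step 5
Reactants: 8 rac-5-[4-(benzyloxy)-3,5-dimethoxyphenyl]furan-2(5H)-one; 10 [(isopropoxydimethylsilyl)methyl]magnesium chloride; 3 4-(benzyloxy)-3,5-dimethoxybenzaldehyde
Product: 12 rac-(3,4-trans,4,5-trans)-3-{[4-(benzyloxy)-3,5-dimethoxyphenyl](hydroxy)methyl}-5-[4-(benzyloxy)-3,5-dimethoxyphenyl]-4-{[isopropoxy(dimethyl)silyl]methyl}dihydrofuran-2(3H)-one (both carbinol epimers; drawn 3S,4R,5R, carbinol S), via chloromagnesium lactone enolate 11 (not isolated)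
Conditions: 10 (1.3 equiv), CuBr·SMe2 (10 mol%), THF, −78 → −40 °C; then 3 (1.6 equiv), −78 °C; aq NH4Cl; crude product taken on directly
Reagents that add atoms: none
Why: The Grignard reagent transmetallates to copper and the cuprate adds to C4 of the enoate (π-complex, oxidative addition at C4, reductive elimination), forming C4–C4′ and the chloromagnesium enolate 11. The cuprate approaches the flat butenolide on the face opposite the C5 aryl group, its only substituent, so C4′ ends up trans to the aryl group. Enolate 11 then adds through C3 to aldehyde 3 in a closed, magnesium-bridged transition state on the face opposite the new C4 substituent, forming C2–C3 with the trans relation on the lactone. No ring is closed, because the lactone already holds O1–C5; when the rings are exchanged later, C3′ turns from ring member into substituent and C2 from substituent into ring member, so the trans lactone maps onto the cis arms of 18. The carbinol centre C2 is not controlled (the ring-locked E-enolate would favour the anti aldol, which is the epimer not drawn) and need not be, since step 9 resets it. The closest known reaction type is the copper-catalysed conjugate addition of Grignard reagents to butenolides with aldol trapping of the enolate, as used for lignan lactones, combined with the established use of this silylmethyl reagent as a hydroxymethyl anion equivalent. The step needs 1,4-addition to win over 1,2-addition and over deprotonation at C5, which copper catalysis at low temperature should secure, and anti,anti diastereoselection, which the C5 aryl group and then the C4 substituent secure; racemisation of 8 through its furanolate would be harmless because the target is meso.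

Step 6
Reactants: 12 the trans,trans silylmethyl aldol lactone
Product: 13 rac-(3,4-trans,4,5-trans)-3-{[4-(benzyloxy)-3,5-dimethoxyphenyl](hydroxy)methyl}-5-[4-(benzyloxy)-3,5-dimethoxyphenyl]-4-(hydroxymethyl)dihydrofuran-2(3H)-one (both carbinol epimers; drawn 3S,4S,5R, carbinol S)
Conditions: 30% H2O2, KF, KHCO3, THF/MeOH (1:1), rt; aq Na2S2O3
Reagents that add atoms: hydrogen peroxide, OO
Why: Tamao oxidation: fluoride and hydroperoxide form a pentacoordinate silicate on the alkoxysilane, C4′ migrates from silicon to oxygen, and hydrolysis frees the primary alcohol. No stereocentre is involved, and a base-induced shift of the lactone onto the new hydroxyl would be harmless because both lactone isomers give 14 in step 7.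

Step 7
Reactants: 13 the hydroxymethyl aldol lactone
Product: 14 rel-(2R,3S,4R)-1,4-bis[4-(benzyloxy)-3,5-dimethoxyphenyl]-2,3-bis(hydroxymethyl)butane-1,4-diol (both C1 epimers; drawn the meso 1S,2R,3S,4R epimer)
Conditions: LiAlH4, THF, 0 °C → rt; aq potassium sodium tartrate
Reagents that add atoms: none
Why: Hydride reduction of the lactone carbonyl C3′ to the primary alcohol, which also liberates the C5 hydroxyl. The benzyl ethers and all stereocentres are untouched.

Step 8
Reactants: 14 the tetraol
Product: 15 rel-(2R,3S,4R)-{1,4-bis[4-(benzyloxy)-3,5-dimethoxyphenyl]-1,4-dihydroxybutane-2,3-diyl}bis(methylene) diacetate (both C1 epimers; drawn the meso 1S,2R,3S,4R epimer)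
Conditions: AcCl (2.1 equiv), 2,4,6-collidine, CH2Cl2, −78 °C
Reagents that add atoms: acetyl chloride, CC(=O)Cl
Why: Kinetically selective acylation: at −78 °C with a hindered pyridine base the two unhindered primary hydroxyls react much faster than the secondary benzylic ones, each of which is flanked by an aryl ring and a branched carbon. The acetates keep the arms from competing as nucleophiles in step 9.

Step 9
Reactants: 15 the bis-acetate diol
Product: 16 [(2S,3R,4S,5R)-2,5-bis[4-(benzyloxy)-3,5-dimethoxyphenyl]tetrahydrofuran-3,4-diyl]bis(methylene) diacetate (meso)
Conditions: BF3·OEt2 (0.3 equiv), CH2Cl2, 0 °C → rt; Et3N quench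
Reagents that add atoms: none
Why: Lewis-acid-promoted SN1 cycloetherification: a benzylic hydroxyl ionises to a cation stabilised by the trialkoxyaryl group and the other benzylic hydroxyl closes the five-membered ring. Because opening of the benzylic C–O bonds is reversible under these conditions, C2 (and C5) should settle trans to the neighbouring acetoxymethyl group, so both carbinol epimers of 15 converge on meso 16 while C3 and C4 are not touched.

Step 10
Reactants: 16 the tetrahydrofuran diacetate
Product: 17 [(2S,3R,4S,5R)-2,5-bis[4-(benzyloxy)-3,5-dimethoxyphenyl]tetrahydrofuran-3,4-diyl]dimethanol (meso)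
Conditions: K2CO3 (cat.), MeOH, rt
Reagents that add atoms: none
Why: Base-catalysed transesterification (methanolysis of both acetates). No centre is epimerisable, and the benzyl ethers keep the benzylic ether bonds inert to base.

Step 11
Reactants: 17 the bis(benzyl ether) diol
Product: 18 [(2S,3R,4S,5R)-2,5-bis(4-hydroxy-3,5-dimethoxyphenyl)tetrahydrofuran-3,4-diyl]dimethanol (meso; CNP0170897.5)
Conditions: H2 (1 atm), 10% Pd/C, EtOAc, rt
Reagents that add atoms: none
Why: Hydrogenolysis of the two aryl benzyl ethers on palladium. The PhCH2–O bonds to phenol oxygen should cleave far faster than the secondary ring C–O bonds under neutral conditions, so the reaction is stopped after two equivalents of H2 and the four stereocentres stay as set.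

## Compound list

1 | syringaldehyde (4-hydroxy-3,5-dimethoxybenzaldehyde) | COc1cc(C=O)cc(OC)c1O | starting material
2 | benzyl bromide | BrCc1ccccc1 | starting material
3 | 4-(benzyloxy)-3,5-dimethoxybenzaldehyde | COc1cc(C=O)cc(OC)c1OCc1ccccc1 | intermediate
4 | ethyl propiolate | CCOC(=O)C#C | starting material
5 | ethyl 3-lithiopropiolate | CCOC(=O)C#C[Li] | intermediate
6 | rac-ethyl 4-[4-(benzyloxy)-3,5-dimethoxyphenyl]-4-hydroxybut-2-ynoate | O[C@@H](c1cc(OC)c(OCc2ccccc2)c(OC)c1)C#CC(=O)OCC | intermediate
7 | rac-ethyl (Z)-4-[4-(benzyloxy)-3,5-dimethoxyphenyl]-4-hydroxybut-2-enoate | O[C@@H](c1cc(OC)c(OCc2ccccc2)c(OC)c1)/C=C\C(=O)OCC | intermediate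
8 | rac-5-[4-(benzyloxy)-3,5-dimethoxyphenyl]furan-2(5H)-one | O=C1O[C@@H](c2cc(OC)c(OCc3ccccc3)c(OC)c2)C=C1 | intermediate
9 | (chloromethyl)isopropoxydimethylsilane | CC(C)O[Si](C)(C)CCl | starting material
10 | [(isopropoxydimethylsilyl)methyl]magnesium chloride | CC(C)O[Si](C)(C)C[Mg]Cl | intermediate
11 | chloromagnesium enolate of rac-trans-5-[4-(benzyloxy)-3,5-dimethoxyphenyl]-4-{[isopropoxy(dimethyl)silyl]methyl}dihydrofuran-2(3H)-one | Cl[Mg]OC1=C[C@@H](C[Si](C)(C)OC(C)C)[C@H](c2cc(OC)c(OCc3ccccc3)c(OC)c2)O1 | intermediate
12 | rac-(3,4-trans,4,5-trans)-3-{[4-(benzyloxy)-3,5-dimethoxyphenyl](hydroxy)methyl}-5-[4-(benzyloxy)-3,5-dimethoxyphenyl]-4-{[isopropoxy(dimethyl)silyl]methyl}dihydrofuran-2(3H)-one (carbinol epimers; one drawn) | COc1cc([C@@H](O)[C@H]2C(=O)O[C@@H](c3cc(OC)c(OCc4ccccc4)c(OC)c3)[C@@H]2C[Si](C)(C)OC(C)C)cc(OC)c1OCc1ccccc1 | intermediate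
13 | rac-(3,4-trans,4,5-trans)-3-{[4-(benzyloxy)-3,5-dimethoxyphenyl](hydroxy)methyl}-5-[4-(benzyloxy)-3,5-dimethoxyphenyl]-4-(hydroxymethyl)dihydrofuran-2(3H)-one (carbinol epimers; one drawn) | COc1cc([C@@H](O)[C@H]2C(=O)O[C@@H](c3cc(OC)c(OCc4ccccc4)c(OC)c3)[C@@H]2CO)cc(OC)c1OCc1ccccc1 | intermediate
14 | rel-(2R,3S,4R)-1,4-bis[4-(benzyloxy)-3,5-dimethoxyphenyl]-2,3-bis(hydroxymethyl)butane-1,4-diol (C1 epimers; meso epimer drawn) | COc1cc([C@@H](O)[C@@H](CO)[C@@H](CO)[C@@H](O)c2cc(OC)c(OCc3ccccc3)c(OC)c2)cc(OC)c1OCc1ccccc1 | intermediate
15 | rel-(2R,3S,4R)-{1,4-bis[4-(benzyloxy)-3,5-dimethoxyphenyl]-1,4-dihydroxybutane-2,3-diyl}bis(methylene) diacetate (C1 epimers; meso epimer drawn) | COc1cc([C@@H](O)[C@@H](COC(C)=O)[C@@H](COC(C)=O)[C@@H](O)c2cc(OC)c(OCc3ccccc3)c(OC)c2)cc(OC)c1OCc1ccccc1 | intermediate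
16 | [(2S,3R,4S,5R)-2,5-bis[4-(benzyloxy)-3,5-dimethoxyphenyl]tetrahydrofuran-3,4-diyl]bis(methylene) diacetate (meso) | COc1cc([C@H]2O[C@@H](c3cc(OC)c(OCc4ccccc4)c(OC)c3)[C@H](COC(C)=O)[C@@H]2COC(C)=O)cc(OC)c1OCc1ccccc1 | intermediate
17 | [(2S,3R,4S,5R)-2,5-bis[4-(benzyloxy)-3,5-dimethoxyphenyl]tetrahydrofuran-3,4-diyl]dimethanol (meso) | COc1cc([C@H]2O[C@@H](c3cc(OC)c(OCc4ccccc4)c(OC)c3)[C@H](CO)[C@@H]2CO)cc(OC)c1OCc1ccccc1 | intermediate
18 | [(2S,3R,4S,5R)-2,5-bis(4-hydroxy-3,5-dimethoxyphenyl)tetrahydrofuran-3,4-diyl]dimethanol (meso) | COc1cc([C@H]2O[C@@H](c3cc(OC)c(O)c(OC)c3)[C@H](CO)[C@@H]2CO)cc(OC)c1O | target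

## Step count and least certain steps

Total step count: 11. Longest linear sequence: 10 steps (1, 2, 3, 5, 6, 7, 8, 9, 10, 11, starting from 1); step 4 is a one-step side branch that joins at step 5.

Step 5 (key step). The most likely failure is deprotonation at C5 by the basic Grignard reagent: this proton is benzylic and vinylogous to the carbonyl, and its loss gives an aromatic furanolate. Slow transfer of the α-silyl alkyl group from copper would make this worse and leave conversion incomplete. The second risk is loss of the aldol adduct by retro-aldol reaction if the mixture warms before the quench. Fallback: separate the two bond formations. Setting out from 8 and 10, the copper-catalysed addition is run with Me3SiCl present, which accelerates the 1,4-addition and traps the enolate as the silyl ketene acetal F1. Mild aqueous work-up gives the trans lactone F2. A separate deprotonation of F2 with LiN(iPr)2 in THF at −78 °C and addition of 3 would then form C2–C3 anti to the C4 substituent, and the sequence comes back to the route at 12.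

Step 9. The benzylic cation can be consumed irreversibly by Friedel–Crafts closure onto the other electron-rich ring (a six-membered aryltetralin) or by loss of H3 or H4 to a styrene. Alternatively, equilibration can stop short and leave C2 or C5 epimers, and acetyl migration to a benzylic hydroxyl would free an arm to compete. Fallback: change the mode of ionisation. Setting out from 15, the benzyl ethers are removed first (H2, Pd/C, EtOAc) to give the bis-phenol diol F3. Free para-hydroxybenzyl alcohols ionise through quinone methides under much milder acid (catalytic camphorsulfonic acid, CH2Cl2, 0 °C), which should close the ring to the diacetate F4 with the same trans preference and less opportunity for C-alkylation. Methanolysis of F4 (K2CO3, MeOH, 0 °C) comes back to the route at 18. This order also keeps hydrogen away from the ring ether, should step 11 show ring C–O cleavage.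

Step 8. Discrimination between two primary and two secondary benzylic hydroxyls may be incomplete, giving under- and over-acylated material. Fallback: use a much bulkier, non-migrating group. Setting out from 14, t-BuPh2SiCl and imidazole in DMF at 0 °C should silylate only the primary hydroxyls, giving the bis-silyl ether diol F5. Ring closure as in step 9 gives the bis-silyl tetrahydrofuran F6, and Bu4NF in THF comes back to the route at 17.

Step 6. The substrate is a β-hydroxy lactone, and the mildly basic peroxide medium may trigger retro-aldol cleavage of C2–C3 before or after the silicon is oxidised; protodesilylation is a lesser risk. Fallback: reverse the order of reduction and oxidation. Setting out from 12, LiAlH4 in THF removes the carbonyl group, so no retro-aldol is possible, and converts Si–O-iPr into Si–H, giving the hydrosilane triol F7. The same H2O2/KF/KHCO3 oxidation, for which an Si–H bond is a competent handle, then comes back to the route at 14.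

Step 3. Hydrogenation may run past the Z-alkene to the saturated hydroxy ester, or the acid used for lactonisation may ionise the electron-rich benzylic alcohol. Fallback: build the butenolide by ring-closing metathesis. Setting out from 3, vinylmagnesium bromide gives the allylic alcohol F8, and acryloyl chloride with Et3N gives the acrylate F9. The second-generation Grubbs catalyst in CH2Cl2 at 40 °C then closes the ring with loss of ethene and comes back to the route at 8.

## Further compounds

F1 | step 5 | rac-trans-{[5-[4-(benzyloxy)-3,5-dimethoxyphenyl]-4-{[isopropoxy(dimethyl)silyl]methyl}-4,5-dihydrofuran-2-yl]oxy}trimethylsilane | C[Si](C)(C)OC1=C[C@@H](C[Si](C)(C)OC(C)C)[C@H](c2cc(OC)c(OCc3ccccc3)c(OC)c2)O1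
F2 | step 5 | rac-trans-5-[4-(benzyloxy)-3,5-dimethoxyphenyl]-4-{[isopropoxy(dimethyl)silyl]methyl}dihydrofuran-2(3H)-one | O=C1C[C@@H](C[Si](C)(C)OC(C)C)[C@H](c2cc(OC)c(OCc3ccccc3)c(OC)c2)O1
F3 | step 9 | rel-(2R,3S,4R)-[1,4-dihydroxy-1,4-bis(4-hydroxy-3,5-dimethoxyphenyl)butane-2,3-diyl]bis(methylene) diacetate (C1 epimers; meso epimer drawn) | COc1cc([C@@H](O)[C@@H](COC(C)=O)[C@@H](COC(C)=O)[C@@H](O)c2cc(OC)c(O)c(OC)c2)cc(OC)c1O
F4 | step 9 | [(2S,3R,4S,5R)-2,5-bis(4-hydroxy-3,5-dimethoxyphenyl)tetrahydrofuran-3,4-diyl]bis(methylene) diacetate (meso) | COc1cc([C@H]2O[C@@H](c3cc(OC)c(O)c(OC)c3)[C@H](COC(C)=O)[C@@H]2COC(C)=O)cc(OC)c1O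
F5 | step 8 | rel-(2R,3S,4R)-1,4-bis[4-(benzyloxy)-3,5-dimethoxyphenyl]-2,3-bis{[(tert-butyldiphenylsilyl)oxy]methyl}butane-1,4-diol (C1 epimers; meso epimer drawn) | COc1cc([C@@H](O)[C@@H](CO[Si](c2ccccc2)(c2ccccc2)C(C)(C)C)[C@@H](CO[Si](c2ccccc2)(c2ccccc2)C(C)(C)C)[C@@H](O)c2cc(OC)c(OCc3ccccc3)c(OC)c2)cc(OC)c1OCc1ccccc1
F6 | step 8 | (2S,3R,4S,5R)-2,5-bis[4-(benzyloxy)-3,5-dimethoxyphenyl]-3,4-bis{[(tert-butyldiphenylsilyl)oxy]methyl}tetrahydrofuran (meso) | COc1cc([C@H]2O[C@@H](c3cc(OC)c(OCc4ccccc4)c(OC)c3)[C@H](CO[Si](c3ccccc3)(c3ccccc3)C(C)(C)C)[C@@H]2CO[Si](c2ccccc2)(c2ccccc2)C(C)(C)C)cc(OC)c1OCc1ccccc1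
F7 | step 6 | rel-(2R,3R,4R)-1,4-bis[4-(benzyloxy)-3,5-dimethoxyphenyl]-3-[(dimethylsilyl)methyl]-2-(hydroxymethyl)butane-1,4-diol (C1 epimers; one drawn) | COc1cc([C@@H](O)[C@@H](CO)[C@@H](C[SiH](C)C)[C@@H](O)c2cc(OC)c(OCc3ccccc3)c(OC)c2)cc(OC)c1OCc1ccccc1
F8 | step 3 | rac-1-[4-(benzyloxy)-3,5-dimethoxyphenyl]prop-2-en-1-ol | O[C@@H](c1cc(OC)c(OCc2ccccc2)c(OC)c1)C=C
F9 | step 3 | rac-1-[4-(benzyloxy)-3,5-dimethoxyphenyl]prop-2-en-1-yl acrylate | C=CC(=O)O[C@@H](c1cc(OC)c(OCc2ccccc2)c(OC)c1)C=C
A1 | alternative 1 | (2R,3S,4R,5S)-3,4-bis(acetoxymethyl)tetrahydrofuran-2,5-dicarboxylic acid (meso; carboxyl groups cis to each other and trans to the neighbouring arms) | OC(=O)[C@H]1O[C@@H](C(O)=O)[C@H](COC(C)=O)[C@@H]1COC(C)=O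
A2 | alternative 1 | 2-(benzyloxy)-5-bromo-1,3-dimethoxybenzene | COc1cc(Br)cc(OC)c1OCc1ccccc1
A3 | alternative 1 | [(2S,3R,4S,5R)-2,5-bis[4-(benzyloxy)-3,5-dimethoxyphenyl]tetrahydrofuran-3,4-diyl]bis(methylene) diacetate (identical with 16) | COc1cc([C@H]2O[C@@H](c3cc(OC)c(OCc4ccccc4)c(OC)c3)[C@H](COC(C)=O)[C@@H]2COC(C)=O)cc(OC)c1OCc1ccccc1
A4 | alternative 2 | rac-methyl 6-endo-[4-(benzyloxy)-3,5-dimethoxyphenyl]-2-oxo-3-oxabicyclo[3.1.0]hexane-1-carboxylate (aryl cis to the lactone CH2) | COC(=O)[C@@]12C(=O)OC[C@@H]1[C@@H]2c1cc(OC)c(OCc2ccccc2)c(OC)c1
A5 | alternative 2 | tin bis(trifluoromethanesulfonate), Sn(OTf)2 | [Sn+2].[O-]S(=O)(=O)C(F)(F)F.[O-]S(=O)(=O)C(F)(F)F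
A6 | alternative 2 | rac-methyl cis-fused 4,6-bis[4-(benzyloxy)-3,5-dimethoxyphenyl]-1-oxotetrahydro-1H,3H-furo[3,4-c]furan-6a-carboxylate (ester on the ring-fusion carbon C3) | COc1cc([C@H]2O[C@@H](c3cc(OC)c(OCc4ccccc4)c(OC)c3)[C@H](CO5)[C@]2(C(=O)OC)C5=O)cc(OC)c1OCc1ccccc1
A7 | alternative 3 | cis-2,5-bis[4-(benzyloxy)-3,5-dimethoxyphenyl]-2,5-dihydrofuran (meso) | COc1cc([C@H]2O[C@@H](c3cc(OC)c(OCc4ccccc4)c(OC)c3)C=C2)cc(OC)c1OCc1ccccc1
A8 | alternative 3 | trichloroacetyl chloride | ClC(=O)C(Cl)(Cl)Cl
A9 | alternative 3 | dichloroketene | O=C=C(Cl)Cl
A10 | alternative 3 | 2,4-bis[4-(benzyloxy)-3,5-dimethoxyphenyl]-7,7-dichloro-3-oxabicyclo[3.2.0]heptan-6-one (cyclobutanone anti to both aryl groups) | COc1cc([C@H]2O[C@@H](c3cc(OC)c(OCc4ccccc4)c(OC)c3)[C@H](C5(Cl)Cl)[C@@H]2C5=O)cc(OC)c1OCc1ccccc1
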